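The target is a depside, cut here inside ring B and not at its hindered ester. Ring B carries the carbonyl on C1', oxygen on C2' and C4' (meta to each other) and propyl on C6'. This pattern maps onto a buta-1,3-diene oxygenated twice at C1 and once at C3 (C2'–C5') and the triple bond of a hex-2-ynoate (C1', C6'). A single Diels–Alder reaction with loss of methanol forms C1'–C2' and C5'–C6', closes ring B and aromatises it with its substitution pattern in place. Its precursor is dibenzyl-protected olivetolic acid whose free O4 has been acylated by unhindered hex-2-ynoic acid; the 2-O-benzyl ether leaves the new 2'-hydroxyl as the only one to methylate.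

Key step: step 8

Remark: diene 5 is drawn as its (1E) isomer; the geometry of the ketene acetal double bond is immaterial, because that carbon becomes aromatic C2'.

Step 1
Reactants: 1 methyl acetoacetate
Product: 3 methyl (2E)-3-methoxybut-2-enoate, via methyl 3,3-dimethoxybutanoate 2 (not isolated)
Conditions: HC(OMe)3, H2SO4 (cat.), MeOH, rt; then distillation
Reagents that add atoms: trimethyl orthoformate, COC(OC)OC
Why: Acid-catalysed ketalisation of the ketone by the orthoester, followed by acid-catalysed loss of methanol on distillation (enol ether formation), should give the conjugated β-methoxy enoate as its thermodynamically preferred E isomer.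

Step 2
Reactants: 3 methyl (2E)-3-methoxybut-2-enoate
Product: 5 (1E)-1,3-dimethoxy-1-(trimethylsilyloxy)buta-1,3-diene, via lithium dienolate 4 (not isolated)
Conditions: LiN(iPr)2, THF, −78 °C; then Me3SiCl, −78 °C to rt; distillation
Reagents that add atoms: chlorotrimethylsilane, C[Si](C)(C)Cl
Why: LiN(iPr)2 removes a γ-proton of the β-methoxy enoate to give the cross-conjugated lithium dienolate, which the hard electrophile Me3SiCl traps on oxygen (O-silylation of an ester dienolate to a vinylketene silyl acetal).

Step 3
Reactants: 6 olivetolic acid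
Product: 7 benzyl 2,4-dihydroxy-6-pentylbenzoate
Conditions: BnBr, KHCO3, DMF, rt
Reagents that add atoms: benzyl bromide, BrCc1ccccc1
Why: SN2 O-alkylation of the carboxylate, the only group that KHCO3 deprotonates, should give the benzyl ester with both phenols free, and room temperature avoids decarboxylation of the β-resorcylic acid.

Step 4
Reactants: 7 benzyl 2,4-dihydroxy-6-pentylbenzoate
Product: 8 benzyl 2-hydroxy-6-pentyl-4-(triisopropylsilyloxy)benzoate
Conditions: iPr3SiCl, imidazole, DMF, 0 °C to rt
Reagents that add atoms: chlorotriisopropylsilane, CC(C)[Si](Cl)(C(C)C)C(C)C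
Why: Selective phenol silylation: the 4-hydroxyl is free and unhindered, whereas the 2-hydroxyl is hydrogen-bonded to the ester carbonyl and should not react with the bulky silyl chloride.

Step 5
Reactants: 8 benzyl 2-hydroxy-6-pentyl-4-(triisopropylsilyloxy)benzoate
Product: 9 benzyl 2-(benzyloxy)-6-pentyl-4-(triisopropylsilyloxy)benzoate
Conditions: BnBr, K2CO3, acetone, reflux
Reagents that add atoms: benzyl bromide, BrCc1ccccc1
Why: Williamson etherification of the remaining, chelated 2-hydroxyl, with the bulky triisopropylsilyl ether expected to resist anhydrous carbonate in acetone.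

Step 6
Reactants: 9 benzyl 2-(benzyloxy)-6-pentyl-4-(triisopropylsilyloxy)benzoate
Product: 10 benzyl 2-(benzyloxy)-4-hydroxy-6-pentylbenzoate
Conditions: Bu4NF, AcOH, THF, 0 °C
Reagents that add atoms: none
Why: Fluoride-induced cleavage of the aryl silyl ether (Si–F bond formation), buffered with acetic acid so that the liberated phenoxide does not attack the benzyl ester.

Step 7
Reactants: 10 benzyl 2-(benzyloxy)-4-hydroxy-6-pentylbenzoate; 11 hex-2-ynoic acid
Product: 12 benzyl 2-(benzyloxy)-4-(hex-2-ynoyloxy)-6-pentylbenzoate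
Conditions: DCC, DMAP (cat.), CH2Cl2, 0 °C
Reagents that add atoms: none
Why: Steglich esterification: the carboxyl of 11 has no flanking substituents and the 4-hydroxyl of 10 lies between two ring CH groups, so the carbodiimide coupling is sterically easy, and the low temperature limits conjugate addition to the activated ynoate.

Step 8
Reactants: 12 benzyl 2-(benzyloxy)-4-(hex-2-ynoyloxy)-6-pentylbenzoate; 5 (1E)-1,3-dimethoxy-1-(trimethylsilyloxy)buta-1,3-diene
Product: 15 benzyl 2-(benzyloxy)-4-[(2-hydroxy-4-methoxy-6-propylbenzoyl)oxy]-6-pentylbenzoate, via cyclohexa-1,4-diene cycloadduct 13 (not isolated), via aryl trimethylsilyl ether 14 (not isolated)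
Conditions: 5 (3 equiv), toluene, 110 °C, sealed tube; then 1 M HCl, THF, rt
Reagents that add atoms: none
Why: The electron-rich diene 5 should add to the electron-poor triple bond of 12 in a concerted but asynchronous [4+2] cycloaddition, in which the bond from the diene CH2 (future C5') to the propyl-bearing alkyne carbon (C6') runs ahead of the bond from the ketene acetal carbon (C2') to the carbonyl-bearing alkyne carbon (C1'), giving the cyclohexa-1,4-diene 13. The mixed methyl silyl ketal carbon of 13 then expels methanol to give the aromatic silyl ether 14, and dilute acid cleaves the O–Si bond to the hydrogen-bonded phenol 15. The closest known reaction is the Diels–Alder benzannulation of 1-alkoxy-1-silyloxy-3-oxygenated butadienes with alkyl alk-2-ynoates to 6-alkyl-β-resorcylates; the aryl ester is a more electron-poor member of the same dienophile class. Ring B, the only new ring, is closed as a six-membered carbocycle by intermolecular union of the four diene carbons with the two alkyne carbons. No stereocentre is created in the product, since the ketal carbon of 13 is racemic and becomes aromatic C2'. The step needs one orientation, secured by matched polarisation (the CH2 terminus is the nucleophilic end of both enol ether units, the alkyne carbon β to the carbonyl is the electrophilic one), and the thermal, Lewis-acid-free conditions should leave the aryl ester, benzyl ester and benzyl ether untouched.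

Step 9
Reactants: 15 benzyl 2-(benzyloxy)-4-[(2-hydroxy-4-methoxy-6-propylbenzoyl)oxy]-6-pentylbenzoate
Product: 16 benzyl 2-(benzyloxy)-4-[(2,4-dimethoxy-6-propylbenzoyl)oxy]-6-pentylbenzoate
Conditions: MeI, K2CO3, acetone, reflux
Reagents that add atoms: iodomethane, CI
Why: Williamson O-methylation of the only free hydroxyl in the molecule; the 2-hydroxyl of ring A is masked as its benzyl ether, so no selectivity between the two hydrogen-bonded positions is required.

Step 10
Reactants: 16 benzyl 2-(benzyloxy)-4-[(2,4-dimethoxy-6-propylbenzoyl)oxy]-6-pentylbenzoate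
Product: 17 4-[(2,4-dimethoxy-6-propylbenzoyl)oxy]-2-hydroxy-6-pentylbenzoic acid (CNP0324837.0)
Conditions: H2 (1 atm), 10% Pd/C, EtOAc, rt
Reagents that add atoms: none
Why: Catalytic hydrogenolysis should cleave both benzylic C–O bonds (ester and ether) under neutral conditions that leave the aryl ester link and the aryl methyl ethers intact.

Compound list
1 | methyl acetoacetate | CC(=O)CC(=O)OC | starting material
2 | methyl 3,3-dimethoxybutanoate (not isolated) | CC(OC)(OC)CC(=O)OC | intermediate
3 | methyl (2E)-3-methoxybut-2-enoate | CO/C(C)=C/C(=O)OC | intermediate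
4 | lithium (1Z)-1,3-dimethoxybuta-1,3-dien-1-olate (not isolated) | [Li+].COC(=C)/C=C(\OC)[O-] | intermediate
5 | (1E)-1,3-dimethoxy-1-(trimethylsilyloxy)buta-1,3-diene | COC(=C)/C=C(\OC)O[Si](C)(C)C | intermediate
6 | olivetolic acid (2,4-dihydroxy-6-pentylbenzoic acid) | CCCCCc1cc(O)cc(O)c1C(=O)O | starting material
7 | benzyl 2,4-dihydroxy-6-pentylbenzoate | CCCCCc1cc(O)cc(O)c1C(=O)OCc1ccccc1 | intermediate
8 | benzyl 2-hydroxy-6-pentyl-4-(triisopropylsilyloxy)benzoate | CCCCCc1cc(O[Si](C(C)C)(C(C)C)C(C)C)cc(O)c1C(=O)OCc1ccccc1 | intermediate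
9 | benzyl 2-(benzyloxy)-6-pentyl-4-(triisopropylsilyloxy)benzoate | CCCCCc1cc(O[Si](C(C)C)(C(C)C)C(C)C)cc(OCc2ccccc2)c1C(=O)OCc1ccccc1 | intermediate
10 | benzyl 2-(benzyloxy)-4-hydroxy-6-pentylbenzoate | CCCCCc1cc(O)cc(OCc2ccccc2)c1C(=O)OCc1ccccc1 | intermediate
11 | hex-2-ynoic acid | CCCC#CC(=O)O | starting material
12 | benzyl 2-(benzyloxy)-4-(hex-2-ynoyloxy)-6-pentylbenzoate | CCCC#CC(=O)Oc1cc(CCCCC)c(C(=O)OCc2ccccc2)c(OCc2ccccc2)c1 | intermediate
13 | benzyl 2-(benzyloxy)-4-{[4,6-dimethoxy-2-propyl-6-(trimethylsilyloxy)cyclohexa-1,4-diene-1-carbonyl]oxy}-6-pentylbenzoate (racemic at the ketal carbon, not isolated) | CCCC1=C(C(=O)Oc2cc(CCCCC)c(C(=O)OCc3ccccc3)c(OCc3ccccc3)c2)C(OC)(O[Si](C)(C)C)C=C(OC)C1 | intermediate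
14 | benzyl 2-(benzyloxy)-4-{[4-methoxy-2-propyl-6-(trimethylsilyloxy)benzoyl]oxy}-6-pentylbenzoate (not isolated) | CCCCCc1cc(OC(=O)c2c(CCC)cc(OC)cc2O[Si](C)(C)C)cc(OCc2ccccc2)c1C(=O)OCc1ccccc1 | intermediate
15 | benzyl 2-(benzyloxy)-4-[(2-hydroxy-4-methoxy-6-propylbenzoyl)oxy]-6-pentylbenzoate | CCCCCc1cc(OC(=O)c2c(CCC)cc(OC)cc2O)cc(OCc2ccccc2)c1C(=O)OCc1ccccc1 | intermediate
16 | benzyl 2-(benzyloxy)-4-[(2,4-dimethoxy-6-propylbenzoyl)oxy]-6-pentylbenzoate | CCCCCc1cc(OC(=O)c2c(CCC)cc(OC)cc2OC)cc(OCc2ccccc2)c1C(=O)OCc1ccccc1 | intermediate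
17 | 4-[(2,4-dimethoxy-6-propylbenzoyl)oxy]-2-hydroxy-6-pentylbenzoic acid | CCCCCc1cc(OC(=O)c2c(CCC)cc(OC)cc2OC)cc(O)c1C(=O)O | target

Total step count: 10 (steps 1–2 make the diene, steps 3–7 the ynoate, steps 8–10 finish).
Longest linear sequence: 8 steps (olivetolic acid 6 to target 17, steps 3–10).

Steps most likely to fail

1. Step 8. The β-propyl-substituted triple bond may cycloadd slowly. Thermal decomposition of the diene, or its attack on the activated aryl ester carbonyl with expulsion of the ring A phenoxide, could then outrun ring formation, and loss of methanol from the adduct may stall. Fallback, setting out from phenol 10 and returning at 16, with ring B made separately and the depside bond formed last by known chemistry: commercial 5-propylbenzene-1,3-diol is O-methylated (MeI, K2CO3, acetone) to 1,3-dimethoxy-5-propylbenzene F1. Vilsmeier–Haack formylation (POCl3, DMF) at the ring position between a methoxy group and the propyl group should give 2,4-dimethoxy-6-propylbenzaldehyde F2. Chlorite oxidation (NaClO2, NaH2PO4, 2-methylbut-2-ene, tBuOH–H2O) then gives 2,4-dimethoxy-6-propylbenzoic acid F3. F3 is condensed with 10 by (CF3CO)2O in toluene at rt, the established mixed-anhydride/acylium esterification of 2,6-disubstituted benzoic acids with phenols, to give 16 directly, so that step 9 is also bypassed.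

2. Step 9. Alkylation of the hydrogen-bonded 2'-hydroxyl may be slow enough that carbonate, or traces of hydroxide or methoxide, cleave or transacylate the aryl ester link. Fallback, setting out from ynoate 12 and returning at 16, in which the C2' methyl ether arrives with the diene and only a non-chelated hydroxyl remains to be methylated: acetyl chloride and 1,1-dimethoxyethene (2 equiv, the second taking up HCl) give 4,4-dimethoxybut-3-en-2-one F4. Kinetic enolisation and silylation (LiN(iPr)2, Me3SiCl, THF, −78 °C) give 1,1-dimethoxy-3-(trimethylsilyloxy)buta-1,3-diene F5. Heating F5 with 12 as in step 8 should give the cyclohexa-1,4-diene cycloadduct F6, which loses methanol to the aryl trimethylsilyl ether F7. Acidic work-up liberates benzyl 2-(benzyloxy)-4-[(4-hydroxy-2-methoxy-6-propylbenzoyl)oxy]-6-pentylbenzoate F8. Its free, acidic 4'-hydroxyl (para to the ester carbonyl) is methylated without base by Me3SiCHN2 in toluene–MeOH to give 16.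

3. Step 5. Under the basic alkylation the silyl group may be lost from O4 or migrate between phenoxides, so that benzyl ends up on O4 as well. Fallback, setting out from 7 and returning at 10, with a base-inert temporary group on O4: allyl bromide (1 equiv) and K2CO3 in acetone at rt alkylate the more acidic 4-hydroxyl to give benzyl 4-(allyloxy)-2-hydroxy-6-pentylbenzoate F9. BnBr and K2CO3 in DMF at 60 °C give benzyl 4-(allyloxy)-2-(benzyloxy)-6-pentylbenzoate F10. Allyl transfer to morpholine catalysed by Pd(PPh3)4 (zerovalent palladium) in THF at rt frees the 4-hydroxyl and gives 10.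

Further compounds
F1 | step 8 | 1,3-dimethoxy-5-propylbenzene | CCCc1cc(OC)cc(OC)c1
F2 | step 8 | 2,4-dimethoxy-6-propylbenzaldehyde | CCCc1cc(OC)cc(OC)c1C=O
F3 | step 8 | 2,4-dimethoxy-6-propylbenzoic acid | CCCc1cc(OC)cc(OC)c1C(=O)O
F4 | step 9 | 4,4-dimethoxybut-3-en-2-one | CC(=O)C=C(OC)OC
F5 | step 9 | 1,1-dimethoxy-3-(trimethylsilyloxy)buta-1,3-diene | COC(OC)=CC(=C)O[Si](C)(C)C
F6 | step 9 | benzyl 2-(benzyloxy)-4-{[6,6-dimethoxy-2-propyl-4-(trimethylsilyloxy)cyclohexa-1,4-diene-1-carbonyl]oxy}-6-pentylbenzoate | CCCC1=C(C(=O)Oc2cc(CCCCC)c(C(=O)OCc3ccccc3)c(OCc3ccccc3)c2)C(OC)(OC)C=C(O[Si](C)(C)C)C1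
F7 | step 9 | benzyl 2-(benzyloxy)-4-{[2-methoxy-6-propyl-4-(trimethylsilyloxy)benzoyl]oxy}-6-pentylbenzoate | CCCCCc1cc(OC(=O)c2c(CCC)cc(O[Si](C)(C)C)cc2OC)cc(OCc2ccccc2)c1C(=O)OCc1ccccc1
F8 | step 9 | benzyl 2-(benzyloxy)-4-[(4-hydroxy-2-methoxy-6-propylbenzoyl)oxy]-6-pentylbenzoate | CCCCCc1cc(OC(=O)c2c(CCC)cc(O)cc2OC)cc(OCc2ccccc2)c1C(=O)OCc1ccccc1
F9 | step 5 | benzyl 4-(allyloxy)-2-hydroxy-6-pentylbenzoate | CCCCCc1cc(OCC=C)cc(O)c1C(=O)OCc1ccccc1
F10 | step 5 | benzyl 4-(allyloxy)-2-(benzyloxy)-6-pentylbenzoate | CCCCCc1cc(OCC=C)cc(OCc2ccccc2)c1C(=O)OCc1ccccc1
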